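(Its constants stand for no real mixture; the flask was simulated.)

The ratio of target to intermediate at rest is what I carried through these flasks.

| flask | starting material | reagent | temperature | time | remark |
|---|---|---|---|---|---|
| maple | 0.50 M | 0.400 M | −5 °C | 5.0 min |  |
| ash | 0.50 M | 0.400 M | 45 °C | 5.0 min |  |
| birch | 0.50 M | 0.400 M |  | 5.0 min | at −5 °C until 4.0 min, from then on at 45 °C |
| alder | 0.50 M | 0.400 M | 20 °C | 5.0 min |  |

    intermediate ⇌ target (K1 = 0.32, k1 = 0.0246 s⁻¹, Ea1 = 78.0 kJ mol⁻¹, ΔH1 = −36.0 kJ mol⁻¹)
    starting material + reagent → intermediate + by-product (k2 = 0.0171 M⁻¹ s⁻¹, Ea2 = 50.0 kJ mol⁻¹)
    (constants at 20 °C)

- the constants hold at 20 °C; other temperatures follow from the activation energies and enthalpies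

1. the flask with the highest amount of target, in percent of the starting material charged ("all alike" if they lie within 1.5 percentage points) (maple / ash / birch / alder / all alike)
2. final target, as a percentage of the starting material charged, in maple
3. final target, as a percentage of the starting material charged, in ash
4. final target, as a percentage of the starting material charged, in birch
5. final target, as a percentage of the starting material charged, in alder

In alder the equilibrium constant gives 24.2 % as the settled share. That is the constant divided by one plus itself: the fraction of intermediate and target together that stands as target once step 1 has relaxed. In alder step 1 relaxes with a half-life of 0.114 min, short against 5.0 min. So I took target there as the settled share of what step 2 had converted, which is thermodynamic control of the pair. Ash has a share of 9.11 %. It is hotter than alder, so I took it as settled too.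

Then I turned the question round: what would ash need to beat alder? Its conversion would have to exceed alder's by a factor of 2.66. But reagent is the limiting reagent, so conversion in ash cannot pass 80.0 % of the starting material. Alder would therefore have to convert less than 30.1 %.

I tested that bar. If alder stopped there, its rate at that end point would be 0.0896 M min⁻¹. Step 2 runs faster before that point, with more of both charges standing, so even at the end-point rate the 0.150 M of the bar takes 1.68 min, shorter than 5.0 min. Integrating step 2 gave alder a conversion of 61.6 %, about twice the bar. So I committed to 14.9 % of target in alder, against a cap of 7.29 % in ash.

I left maple and birch open. Maple's share of 55.9 % is larger than alder's. But from the coldest flask to the hottest, step 1 speeds up by a factor of 240, more than step 2 with 34, so I could not assume that step 1 had relaxed in maple.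

The forecast named alder, with 3.7 % in maple, 7.2 % in ash, 5.8 % in birch and 14.8 % in alder, and said that “the intermediate temperature of alder wins clearly”.

Alder gave 14.8 % of target, more than maple at 3.71 %, ash at 7.17 % and birch at 5.79 %. Target over target plus intermediate in alder read 24.0 %, against the settled share of 24.2 %. I then took the neighbour flask, alder with 0.68 M of reagent and the rest held. The same integration gave it a conversion of 85.2 %, and the share turned that into 20.6 % of target. That neighbour flask held 64.7 % as intermediate and 20.5 % as target.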